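**Plan**

- Retrosynthesis: the C5–Cl bond is cut first (late electrophilic chlorination), then the pyran O2–C3 bond (6-endo closure of the C1 enol oxygen onto a C4≡C3 alkyne). C6–C7 and C4a–C8a are then cut together. This splits the carbocycle into a C7–C8–C8a piece (methyl ketone plus vinylstannane, masked as a 4H-1,3-dioxin) and a C4a–C5–C6 piece (a Z-β-iodoenal that carries the alkyne and the whole side chain).
- Enabling feature: the carbocycle C4a–C5–C6–C7–C8–C8a holds an α-ketol (C6 ketone next to the C7 tertiary carbinol, a benzoin retron). In a 1,4 relation to that bond lies C4a–C8a, the central sp2–sp2 bond of the dienol ether O2–C1=C8a–C4a=C5 (a vinyl–vinyl coupling retron). Two three-carbon ambiphiles can therefore be joined in a formal [3+3] annulation.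
- Forward order: side-chain enyne to iodoenal (steps 1–8); dioxin stannyl ketone (steps 9–14); the annulation closes the carbocycle (step 15); ketal removal and gold cyclisation close the pyran (step 16); chlorination ends the route (step 17). Tin and iodine leave in the key step. The dioxin (a temporary ring tying the C8 oxygen to the C1 enol oxygen) and the dioxolane leave in step 16. The alkyne is the latent C3–C4 unit of the pyran.
- Stereochemistry: C4′ and C5′ come from L-isoleucic acid; C3′ from a chelation-controlled MeMgBr addition; the E alkene from directed trans-hydroalumination; C8 from an (S)-proline aldol; C7 is set in the key step by a chiral triazolylidene, reinforced by the substrate.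

Key step: step 15

Assumption: the aminoindanol-derived triazolium salt is used as the enantiomer whose facial preference matches the substrate bias toward the 7,8-cis diol, and compounds 1 and 10 are taken as purchasable.

**Route**

Step 1
Reactants: 1 (2S,3S)-2-hydroxy-3-methylpentanoic acid (L-isoleucic acid)
Product: 2 (2S,3S)-2-hydroxy-N-methoxy-N,3-dimethylpentanamide
Conditions: MeNHOMe·HCl, 1-ethyl-3-(3-dimethylaminopropyl)carbodiimide hydrochloride, HOBt, N-methylmorpholine, CH2Cl2, 0 °C to rt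
Reagents that add atoms: N,O-dimethylhydroxylamine hydrochloride, CNOC.Cl
Why: Carbodiimide-mediated amide coupling of the α-hydroxy acid should give the N-methoxy-N-methylamide without touching either stereocenter.

Step 2
Reactants: 2 (2S,3S)-2-hydroxy-N-methoxy-N,3-dimethylpentanamide; 3 1,4-bis(trimethylsilyl)buta-1,3-diyne
Product: 5 (6S,7S)-6-hydroxy-7-methyl-1-(trimethylsilyl)nona-1,3-diyn-5-one, via lithium (trimethylsilyl)butadiynide 4 (not isolated)
Conditions: 3, MeLi·LiBr, Et2O, rt; then 2, THF, −78 to −20 °C; aq. NH4Cl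
Reagents that add atoms: none
Why: MeLi·LiBr cleaves one C–Si bond of 3 to the lithium diynide, whose addition to the N-methoxy-N-methylamide should stop at the chelated tetrahedral intermediate and release the ynone on work-up (acylation of an organolithium by an N-methoxy-N-methylamide).

Step 3
Reactants: 5 (6S,7S)-6-hydroxy-7-methyl-1-(trimethylsilyl)nona-1,3-diyn-5-one
Product: 6 (5R,6S,7S)-5,7-dimethyl-1-(trimethylsilyl)nona-1,3-diyne-5,6-diol
Conditions: MeMgBr (3.5 equiv), THF/CH2Cl2, −78 °C; aq. NH4Cl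
Reagents that add atoms: methylmagnesium bromide, C[Mg]Br
Why: The magnesium alkoxide of the α-hydroxy ketone forms a five-membered chelate and the methyl group should add 1,2 to the face opposite the sec-butyl group, which sets the tertiary carbinol as 5R (chelation-controlled Grignard addition).

Step 4
Reactants: 6 (5R,6S,7S)-5,7-dimethyl-1-(trimethylsilyl)nona-1,3-diyne-5,6-diol
Product: 8 (3E,5R,6S,7S)-5,7-dimethylnon-3-en-1-yne-5,6-diol, via silylated enyne diol 7 (not isolated)
Conditions: NaAlH2(OCH2CH2OMe)2, THF, 0 °C to rt; then MeOH, K2CO3, rt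
Reagents that add atoms: none
Why: The tertiary propargylic alkoxide should deliver hydride only to the proximal triple bond, protonolysis of the trans-alkenylaluminate gives the E alkene, and methanolysis then removes the silyl group (alkoxide-directed trans-hydroalumination).

Step 5
Reactants: 8 (3E,5R,6S,7S)-5,7-dimethylnon-3-en-1-yne-5,6-diol
Product: 9 (4S,5R)-4-[(2S)-butan-2-yl]-5-[(1E)-but-1-en-3-yn-1-yl]-2,2,5-trimethyl-1,3-dioxolane
Conditions: Me2C(OMe)2, pyridinium p-toluenesulfonate (cat.), CH2Cl2, rt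
Reagents that add atoms: 2,2-dimethoxypropane, COC(C)(C)OC
Why: Acid-catalysed transketalisation should tie the 1,2-diol as an isopropylidene ketal that survives base, hydride and the coupling steps (acetonide formation).

Step 6
Reactants: 9 (4S,5R)-4-[(2S)-butan-2-yl]-5-[(1E)-but-1-en-3-yn-1-yl]-2,2,5-trimethyl-1,3-dioxolane; 10 3-bromoprop-2-yn-1-ol
Product: 11 (6E)-7-[(4R,5S)-5-[(2S)-butan-2-yl]-2,2,4-trimethyl-1,3-dioxolan-4-yl]hept-6-ene-2,4-diyn-1-ol
Conditions: CuCl (5 mol%), NH2OH·HCl (cat.), n-BuNH2, H2O/Et2O, 0 °C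
Reagents that add atoms: none
Why: The copper acetylide of 9 should couple with the 1-bromoalkyne to give the unsymmetrical 1,3-diyne (Cadiot–Chodkiewicz coupling).

Step 7
Reactants: 11 (6E)-7-[(4R,5S)-5-[(2S)-butan-2-yl]-2,2,4-trimethyl-1,3-dioxolan-4-yl]hept-6-ene-2,4-diyn-1-ol
Product: 13 (2Z,6E)-7-[(4R,5S)-5-[(2S)-butan-2-yl]-2,2,4-trimethyl-1,3-dioxolan-4-yl]-3-iodohepta-2,6-dien-4-yn-1-ol, via cyclic alkenylaluminate 12 (not isolated)
Conditions: NaAlH2(OCH2CH2OMe)2, THF, 0 °C; then I2, −78 to 0 °C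
Reagents that add atoms: iodine, II
Why: The primary propargylic alkoxide directs trans-hydroalumination so that aluminium ends on C3 in the five-membered aluminate 12, and iodinolysis with retention should give the vinyl iodide with iodine cis to the CH2OH group, 2Z (directed hydroalumination–iodination).

Step 8
Reactants: 13 (2Z,6E)-7-[(4R,5S)-5-[(2S)-butan-2-yl]-2,2,4-trimethyl-1,3-dioxolan-4-yl]-3-iodohepta-2,6-dien-4-yn-1-ol
Product: 14 (2Z,6E)-7-[(4R,5S)-5-[(2S)-butan-2-yl]-2,2,4-trimethyl-1,3-dioxolan-4-yl]-3-iodohepta-2,6-dien-4-ynal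
Conditions: MnO2, CH2Cl2, rt
Reagents that add atoms: none
Why: MnO2 should oxidise only the allylic primary alcohol and leave the vinyl iodide geometry untouched (allylic oxidation).

Step 9
Reactants: 15 2,2-dimethyl-1,3-dioxan-5-one; 16 acetaldehyde
Product: 17 (4S)-4-[(1S)-1-hydroxyethyl]-2,2-dimethyl-1,3-dioxan-5-one
Conditions: (S)-proline (30 mol%), DMF, 4 °C
Reagents that add atoms: none
Why: The enamine of 15 with (S)-proline adds to acetaldehyde through a hydrogen-bonded closed transition state, which should give the anti aldol and set C4 of the dioxanone as S (the future C8 of the target) under catalyst control, while the carbinol center is oxidised away later (proline-catalysed direct aldol reaction).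

Step 10
Reactants: 17 (4S)-4-[(1S)-1-hydroxyethyl]-2,2-dimethyl-1,3-dioxan-5-one
Product: 18 (4S)-2,2-dimethyl-4-[(1S)-1-(triethylsilyloxy)ethyl]-1,3-dioxan-5-one
Conditions: Et3SiCl, imidazole, CH2Cl2, 0 °C
Reagents that add atoms: chlorotriethylsilane, CC[Si](Cl)(CC)CC
Why: Silyl ether formation should block the secondary alcohol during the enolisation that follows.

Step 11
Reactants: 18 (4S)-2,2-dimethyl-4-[(1S)-1-(triethylsilyloxy)ethyl]-1,3-dioxan-5-one
Product: 20 (4S)-2,2-dimethyl-4-[(1S)-1-(triethylsilyloxy)ethyl]-4H-1,3-dioxin-5-yl trifluoromethanesulfonate, via lithium enolate 19 (not isolated)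
Conditions: LiN(SiMe3)2, THF, −78 °C; then PhNTf2, −78 to 0 °C; aq. NH4Cl
Reagents that add atoms: N-phenylbis(trifluoromethanesulfonimide), O=S(=O)(N(c1ccccc1)S(=O)(=O)C(F)(F)F)C(F)(F)F
Why: Kinetic deprotonation should take place at the unsubstituted CH2 group, and O-sulfonylation of the enolate fixes the enol triflate with the C4 stereocenter untouched (kinetic enol triflate formation).

Step 12
Reactants: 20 (4S)-2,2-dimethyl-4-[(1S)-1-(triethylsilyloxy)ethyl]-4H-1,3-dioxin-5-yl trifluoromethanesulfonate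
Product: 21 triethyl{(1S)-1-[(4S)-2,2-dimethyl-5-(trimethylstannyl)-4H-1,3-dioxin-4-yl]ethoxy}silane
Conditions: Me3SnSnMe3, Pd(PPh3)4 (5 mol%), LiCl, THF, 60 °C
Reagents that add atoms: hexamethylditin, C[Sn](C)(C)[Sn](C)(C)C
Why: Oxidative addition of the vinyl triflate to zerovalent palladium, transmetalation with the ditin and reductive elimination should give the vinylstannane (palladium-catalysed stannylation of an enol triflate).

Step 13
Reactants: 21 triethyl{(1S)-1-[(4S)-2,2-dimethyl-5-(trimethylstannyl)-4H-1,3-dioxin-4-yl]ethoxy}silane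
Product: 22 (1S)-1-[(4S)-2,2-dimethyl-5-(trimethylstannyl)-4H-1,3-dioxin-4-yl]ethan-1-ol
Conditions: Bu4NF, THF, 0 °C; aq. NH4Cl
Reagents that add atoms: none
Why: Fluoride should cleave the triethylsilyl ether under non-acidic conditions that spare the enol ketal and the vinylstannane (desilylation).

Step 14
Reactants: 22 (1S)-1-[(4S)-2,2-dimethyl-5-(trimethylstannyl)-4H-1,3-dioxin-4-yl]ethan-1-ol
Product: 23 1-[(4S)-2,2-dimethyl-5-(trimethylstannyl)-4H-1,3-dioxin-4-yl]ethan-1-one
Conditions: Pr4N[RuO4] (5 mol%), N-methylmorpholine N-oxide, 4 Å molecular sieves, CH2Cl2, 0 °C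
Reagents that add atoms: none
Why: Catalytic perruthenate with the amine oxide should oxidise the secondary alcohol to the methyl ketone under neutral conditions that do not epimerise the adjacent C4 center (catalytic perruthenate oxidation).

Step 15
Reactants: 23 1-[(4S)-2,2-dimethyl-5-(trimethylstannyl)-4H-1,3-dioxin-4-yl]ethan-1-one; 14 (2Z,6E)-7-[(4R,5S)-5-[(2S)-butan-2-yl]-2,2,4-trimethyl-1,3-dioxolan-4-yl]-3-iodohepta-2,6-dien-4-ynal
Product: 25 (8R,8aR)-5-{(3E)-4-[(4R,5S)-5-[(2S)-butan-2-yl]-2,2,4-trimethyl-1,3-dioxolan-4-yl]but-3-en-1-yn-1-yl}-8-hydroxy-2,2,8-trimethyl-8,8a-dihydro-7H-1,3-benzodioxin-7-one, via Z-dienal 24 (not isolated)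
Conditions: Pd2(dba)3 (5 mol%), AsPh3 (20 mol%), N-methylpyrrolidone, rt; then cis-2-(pentafluorophenyl)-5a,10b-dihydro-4H,6H-indeno[2,1-b][1,2,4]triazolo[4,3-d][1,4]oxazin-2-ium tetrafluoroborate (20 mol%) of the handedness that delivers the drawn C7 configuration, i-Pr2NEt (20 mol%), rt
Reagents that add atoms: none
Why: Proposed new method: a zerovalent-palladium Stille coupling of vinylstannane 23 with Z-β-iodoenal 14 (oxidative addition, tin-to-palladium transmetalation, reductive elimination, both alkene geometries retained) forms C4a–C8a and places the C6 aldehyde cis to the dioxin; the triazolylidene then adds to that aldehyde, the derived aminoenol (an acyl anion equivalent at C6) attacks the C7 methyl ketone, and the carbene is expelled, forming C6–C7. The closest known reaction types are the Stille coupling of β-haloenals and the carbene-catalysed intramolecular crossed aldehyde–ketone benzoin reaction that gives six-membered tertiary α-ketols, run here in relay in one flask and with a vinylogous-formate dienal as the acyl donor. The carbocycle closes by 6-exo-trig attack on the ketone carbonyl. The only new stereocenter, C7, is set by the chiral triazolylidene and reinforced by the substrate, because the dioxin holds the C8–O bond pseudoequatorial so that closure with the methyl group pseudoequatorial and the carbonyl oxygen pseudoaxial gives the 7,8-cis (7R,8R) pattern. The step needs 1,2-addition of the acyl anion equivalent instead of β-protonation, which the fully substituted β-carbon C4a and the six-membered intramolecular ketone trap should secure, and it needs C8 to stay configurationally intact, which the catalytic amount of weak base and the fast ring closure should secure.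

Step 16
Reactants: 25 (8R,8aR)-5-{(3E)-4-[(4R,5S)-5-[(2S)-butan-2-yl]-2,2,4-trimethyl-1,3-dioxolan-4-yl]but-3-en-1-yn-1-yl}-8-hydroxy-2,2,8-trimethyl-8,8a-dihydro-7H-1,3-benzodioxin-7-one
Product: 27 (7R,8R)-3-[(1E,3R,4S,5S)-3,4-dihydroxy-3,5-dimethylhept-1-en-1-yl]-7,8-dihydroxy-7-methyl-7,8-dihydro-6H-isochromen-6-one, via hydroxymethylidene enone 26 (not isolated)
Conditions: CF3CO2H/H2O (9:1), CH2Cl2, 0 °C; then Au(OAc)3 (5 mol%), MeCN, rt
Reagents that add atoms: none
Why: Aqueous acid should hydrolyse the vinylogous acyl ketal of the dioxin and the dioxolane, and the freed hydroxymethylidene oxygen (its geometry equilibrates through the aldehyde tautomer) then adds 6-endo-dig to the gold-activated, vinyl-substituted alkyne carbon C3, with protodeauration giving the 4-alkylidene pyran (gold-catalysed cycloisomerisation of an alkynyl enol).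

Step 17
Reactants: 27 (7R,8R)-3-[(1E,3R,4S,5S)-3,4-dihydroxy-3,5-dimethylhept-1-en-1-yl]-7,8-dihydroxy-7-methyl-7,8-dihydro-6H-isochromen-6-one
Product: 28 (7R,8R)-5-chloro-3-[(1E,3R,4S,5S)-3,4-dihydroxy-3,5-dimethylhept-1-en-1-yl]-7,8-dihydroxy-7-methyl-7,8-dihydro-6H-isochromen-6-one
Conditions: N-chlorosuccinimide (1.05 equiv), MeCN, 0 °C to rt
Reagents that add atoms: N-chlorosuccinimide, O=C1CCC(=O)N1Cl
Why: C5 is the α-carbon of the doubly vinylogous ester and its most nucleophilic position, so it should take up the electrophilic chlorine, and loss of the C5 proton restores the chromophore (electrophilic α-halogenation of a vinylogous ester).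

**Compound list**

1 | (2S,3S)-2-hydroxy-3-methylpentanoic acid | CC[C@H](C)[C@H](O)C(=O)O | starting material
2 | (2S,3S)-2-hydroxy-N-methoxy-N,3-dimethylpentanamide | CC[C@H](C)[C@H](O)C(=O)N(C)OC | intermediate
3 | 1,4-bis(trimethylsilyl)buta-1,3-diyne | C[Si](C)(C)C#CC#C[Si](C)(C)C | starting material
4 | lithium (trimethylsilyl)butadiynide | [Li]C#CC#C[Si](C)(C)C | intermediate
5 | (6S,7S)-6-hydroxy-7-methyl-1-(trimethylsilyl)nona-1,3-diyn-5-one | CC[C@H](C)[C@H](O)C(=O)C#CC#C[Si](C)(C)C | intermediate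
6 | (5R,6S,7S)-5,7-dimethyl-1-(trimethylsilyl)nona-1,3-diyne-5,6-diol | CC[C@H](C)[C@H](O)[C@](C)(O)C#CC#C[Si](C)(C)C | intermediate
7 | (3E,5R,6S,7S)-5,7-dimethyl-1-(trimethylsilyl)non-3-en-1-yne-5,6-diol | CC[C@H](C)[C@H](O)[C@](C)(O)/C=C/C#C[Si](C)(C)C | intermediate
8 | (3E,5R,6S,7S)-5,7-dimethylnon-3-en-1-yne-5,6-diol | CC[C@H](C)[C@H](O)[C@](C)(O)/C=C/C#C | intermediate
9 | (4S,5R)-4-[(2S)-butan-2-yl]-5-[(1E)-but-1-en-3-yn-1-yl]-2,2,5-trimethyl-1,3-dioxolane | CC[C@H](C)[C@@H]1OC(C)(C)O[C@]1(C)/C=C/C#C | intermediate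
10 | 3-bromoprop-2-yn-1-ol | OCC#CBr | starting material
11 | (6E)-7-[(4R,5S)-5-[(2S)-butan-2-yl]-2,2,4-trimethyl-1,3-dioxolan-4-yl]hept-6-ene-2,4-diyn-1-ol | CC[C@H](C)[C@@H]1OC(C)(C)O[C@]1(C)/C=C/C#CC#CCO | intermediate
12 | sodium 3-{(3E)-4-[(4R,5S)-5-[(2S)-butan-2-yl]-2,2,4-trimethyl-1,3-dioxolan-4-yl]but-3-en-1-yn-1-yl}-2,2-bis(2-methoxyethoxy)-2,5-dihydro-1,2-oxaaluminol-2-uide (cyclic alkenylaluminate) | CC[C@H](C)[C@@H]1OC(C)(C)O[C@]1(C)/C=C/C#CC2=CCO[Al-]2(OCCOC)OCCOC.[Na+] | intermediate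
13 | (2Z,6E)-7-[(4R,5S)-5-[(2S)-butan-2-yl]-2,2,4-trimethyl-1,3-dioxolan-4-yl]-3-iodohepta-2,6-dien-4-yn-1-ol | CC[C@H](C)[C@@H]1OC(C)(C)O[C@]1(C)/C=C/C#C/C(I)=C/CO | intermediate
14 | (2Z,6E)-7-[(4R,5S)-5-[(2S)-butan-2-yl]-2,2,4-trimethyl-1,3-dioxolan-4-yl]-3-iodohepta-2,6-dien-4-ynal | CC[C@H](C)[C@@H]1OC(C)(C)O[C@]1(C)/C=C/C#C/C(I)=C/C=O | intermediate
15 | 2,2-dimethyl-1,3-dioxan-5-one | CC1(C)OCC(=O)CO1 | starting material
16 | acetaldehyde | CC=O | starting material
17 | (4S)-4-[(1S)-1-hydroxyethyl]-2,2-dimethyl-1,3-dioxan-5-one | C[C@H](O)[C@@H]1OC(C)(C)OCC1=O | intermediate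
18 | (4S)-2,2-dimethyl-4-[(1S)-1-(triethylsilyloxy)ethyl]-1,3-dioxan-5-one | C[C@H](O[Si](CC)(CC)CC)[C@@H]1OC(C)(C)OCC1=O | intermediate
19 | lithium (4S)-2,2-dimethyl-4-[(1S)-1-(triethylsilyloxy)ethyl]-4H-1,3-dioxin-5-olate | C[C@H](O[Si](CC)(CC)CC)[C@@H]1OC(C)(C)OC=C1O[Li] | intermediate
20 | (4S)-2,2-dimethyl-4-[(1S)-1-(triethylsilyloxy)ethyl]-4H-1,3-dioxin-5-yl trifluoromethanesulfonate | C[C@H](O[Si](CC)(CC)CC)[C@@H]1OC(C)(C)OC=C1OS(=O)(=O)C(F)(F)F | intermediate
21 | triethyl{(1S)-1-[(4S)-2,2-dimethyl-5-(trimethylstannyl)-4H-1,3-dioxin-4-yl]ethoxy}silane | C[C@H](O[Si](CC)(CC)CC)[C@@H]1OC(C)(C)OC=C1[Sn](C)(C)C | intermediate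
22 | (1S)-1-[(4S)-2,2-dimethyl-5-(trimethylstannyl)-4H-1,3-dioxin-4-yl]ethan-1-ol | C[C@H](O)[C@@H]1OC(C)(C)OC=C1[Sn](C)(C)C | intermediate
23 | 1-[(4S)-2,2-dimethyl-5-(trimethylstannyl)-4H-1,3-dioxin-4-yl]ethan-1-one | CC(=O)[C@@H]1OC(C)(C)OC=C1[Sn](C)(C)C | intermediate
24 | (2Z,6E)-3-[(4R)-4-acetyl-2,2-dimethyl-4H-1,3-dioxin-5-yl]-7-[(4R,5S)-5-[(2S)-butan-2-yl]-2,2,4-trimethyl-1,3-dioxolan-4-yl]hepta-2,6-dien-4-ynal | CC[C@H](C)[C@@H]1OC(C)(C)O[C@]1(C)/C=C/C#C/C(=C/C=O)C2=COC(C)(C)O[C@H]2C(C)=O | intermediate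
25 | (8R,8aR)-5-{(3E)-4-[(4R,5S)-5-[(2S)-butan-2-yl]-2,2,4-trimethyl-1,3-dioxolan-4-yl]but-3-en-1-yn-1-yl}-8-hydroxy-2,2,8-trimethyl-8,8a-dihydro-7H-1,3-benzodioxin-7-one | CC[C@H](C)[C@@H]1OC(C)(C)O[C@]1(C)/C=C/C#CC2=CC(=O)[C@](C)(O)[C@@H]3OC(C)(C)OC=C23 | intermediate
26 | (5R,6R)-3-[(3E,5R,6S,7S)-5,6-dihydroxy-5,7-dimethylnon-3-en-1-yn-1-yl]-5,6-dihydroxy-4-(hydroxymethylidene)-6-methylcyclohex-2-en-1-one | CC[C@H](C)[C@H](O)[C@](C)(O)/C=C/C#CC1=CC(=O)[C@](C)(O)[C@H](O)C1=CO | intermediate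
27 | (7R,8R)-3-[(1E,3R,4S,5S)-3,4-dihydroxy-3,5-dimethylhept-1-en-1-yl]-7,8-dihydroxy-7-methyl-7,8-dihydro-6H-isochromen-6-one | CC[C@H](C)[C@H](O)[C@](C)(O)/C=C/C1=CC2=CC(=O)[C@](C)(O)[C@H](O)C2=CO1 | intermediate
28 | (7R,8R)-5-chloro-3-[(1E,3R,4S,5S)-3,4-dihydroxy-3,5-dimethylhept-1-en-1-yl]-7,8-dihydroxy-7-methyl-7,8-dihydro-6H-isochromen-6-one | CC[C@H](C)[C@H](O)[C@](C)(O)/C=C/C1=CC2=C(Cl)C(=O)[C@](C)(O)[C@H](O)C2=CO1 | target

**Count and risks**

Total steps: 17. Longest linear sequence: 11 steps (steps 1 to 8, then 15, 16 and 17).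

Steps most likely to fail:

1. Step 15 (proposed new method). The aminoenol may be protonated at carbon instead of adding to the ketone. The base may epimerise C8 or move the enol-ether double bond into conjugation with the ketone. The carbene may be bound by palladium or tin residues, and the Z-dienal may rest as its oxa-6π valence isomer. Fallback with known chemistry: starting from 23 and 14, the Stille coupling is run alone under the same palladium conditions and dienal 24 is isolated. SmI2 in THF at −78 °C then effects intramolecular ketyl (pinacol) coupling of the aldehyde with the methyl ketone, with samarium bridging the ketyl oxygen and the C8 oxygen, to give (7S,8S,8aR)-5-{(3E)-4-[(4R,5S)-5-[(2S)-butan-2-yl]-2,2,4-trimethyl-1,3-dioxolan-4-yl]but-3-en-1-yn-1-yl}-2,2,8-trimethyl-8,8a-dihydro-7H-1,3-benzodioxine-7,8-diol F1. Selective oxidation of its secondary allylic carbinol with MnO2 returns the route at 25.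

2. Step 16. The freed C8 hydroxyl may attack the alkyne in a 5-exo mode, the acid may ionise the tertiary allylic carbinol of the side chain, and ketal cleavage may be incomplete. Fallback with a staged order: starting from 25, AcOH/THF/H2O at 0 °C opens only the labile dioxin ketal to (5R,6R)-3-{(3E)-4-[(4R,5S)-5-[(2S)-butan-2-yl]-2,2,4-trimethyl-1,3-dioxolan-4-yl]but-3-en-1-yn-1-yl}-5,6-dihydroxy-4-(hydroxymethylidene)-6-methylcyclohex-2-en-1-one F2. AgOTf (5 mol%) closes the pyran to (7R,8R)-3-{(E)-2-[(4R,5S)-5-[(2S)-butan-2-yl]-2,2,4-trimethyl-1,3-dioxolan-4-yl]ethenyl}-7,8-dihydroxy-7-methyl-7,8-dihydro-6H-isochromen-6-one F3. N-chlorosuccinimide gives its 5-chloro derivative (7R,8R)-3-{(E)-2-[(4R,5S)-5-[(2S)-butan-2-yl]-2,2,4-trimethyl-1,3-dioxolan-4-yl]ethenyl}-5-chloro-7,8-dihydroxy-7-methyl-7,8-dihydro-6H-isochromen-6-one F4. Removal of the dioxolane with 1 M HCl in THF as the last operation returns the route at 28.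

3. Step 9. Acetaldehyde may self-condense and enamine turnover may be slow, which would lower conversion and erode selectivity. Fallback by resolution: starting from 15 and 16, the lithium enolate (LiN(i-Pr)2, THF, −78 °C) gives the racemic anti aldol through a closed six-membered transition state, that is 17 together with its enantiomer (4R)-4-[(1R)-1-hydroxyethyl]-2,2-dimethyl-1,3-dioxan-5-one F5. Candida antarctica lipase B with vinyl acetate should acylate the (1R) carbinol to (1R)-1-[(4R)-2,2-dimethyl-5-oxo-1,3-dioxan-4-yl]ethyl acetate F6 and leave the (1S) alcohol. The unreacted alcohol is separated and the route resumes at 17.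

Further compounds
F1 | step 15 | (7S,8S,8aR)-5-{(3E)-4-[(4R,5S)-5-[(2S)-butan-2-yl]-2,2,4-trimethyl-1,3-dioxolan-4-yl]but-3-en-1-yn-1-yl}-2,2,8-trimethyl-8,8a-dihydro-7H-1,3-benzodioxine-7,8-diol | CC[C@H](C)[C@@H]1OC(C)(C)O[C@]1(C)/C=C/C#CC2=C[C@H](O)[C@](C)(O)[C@@H]3OC(C)(C)OC=C23
F2 | step 16 | (5R,6R)-3-{(3E)-4-[(4R,5S)-5-[(2S)-butan-2-yl]-2,2,4-trimethyl-1,3-dioxolan-4-yl]but-3-en-1-yn-1-yl}-5,6-dihydroxy-4-(hydroxymethylidene)-6-methylcyclohex-2-en-1-one | CC[C@H](C)[C@@H]1OC(C)(C)O[C@]1(C)/C=C/C#CC2=CC(=O)[C@](C)(O)[C@H](O)C2=CO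
F3 | step 16 | (7R,8R)-3-{(E)-2-[(4R,5S)-5-[(2S)-butan-2-yl]-2,2,4-trimethyl-1,3-dioxolan-4-yl]ethenyl}-7,8-dihydroxy-7-methyl-7,8-dihydro-6H-isochromen-6-one | CC[C@H](C)[C@@H]1OC(C)(C)O[C@]1(C)/C=C/C3=CC4=CC(=O)[C@](C)(O)[C@H](O)C4=CO3
F4 | step 16 | (7R,8R)-3-{(E)-2-[(4R,5S)-5-[(2S)-butan-2-yl]-2,2,4-trimethyl-1,3-dioxolan-4-yl]ethenyl}-5-chloro-7,8-dihydroxy-7-methyl-7,8-dihydro-6H-isochromen-6-one | CC[C@H](C)[C@@H]1OC(C)(C)O[C@]1(C)/C=C/C3=CC4=C(Cl)C(=O)[C@](C)(O)[C@H](O)C4=CO3
F5 | step 9 | (4R)-4-[(1R)-1-hydroxyethyl]-2,2-dimethyl-1,3-dioxan-5-one | C[C@@H](O)[C@H]1OC(C)(C)OCC1=O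
F6 | step 9 | (1R)-1-[(4R)-2,2-dimethyl-5-oxo-1,3-dioxan-4-yl]ethyl acetate | C[C@@H](OC(C)=O)[C@H]1OC(C)(C)OCC1=O
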